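The target is a germacranolide: a ten-membered carbocycle (C1–C10) carrying a C4–C5 cis-epoxide and a fused butenolide (O–C6, C7=C11, C12). Because the lactone-bearing C6 and the olefinic C7 are adjacent ring atoms, both are cut together: with C7 as a ketone, C6 becomes an activated electrophile. In one operation the carboxylate of a 2-phosphono-3-alkoxypropanoic acid displaces a 6β-mesylate with inversion (O–C6) and the resulting ester closes by intramolecular Horner–Wadsworth–Emmons olefination (C7=C11). The precursor, an epoxy α-mesyloxy cyclodecanone, comes from a Brown crotylation, a Brown alkoxyallylation and a Nozaki–Hiyama–Kishi ring closure; the temporary C7 stereocenter controls C6, whose hydroxyl directs the epoxidation.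

Key step: step 18

Remark: ring positions are cited in germacrane numbering (C1 = acetoxy carbon; C4 and C10 = methyl-bearing carbons; C6–C7–C8 = oxygenated triad; C11–C13 = lactone side carbons; α/β = below/above the ring in the usual drawing); the ester read from the SMILES is the (E)-2-methylbut-2-enoate (tiglate).
Assumption: acetaldehyde N,N-dimethylhydrazone, allyl 4-methoxyphenyl ether and ethyl 2-(diethoxyphosphoryl)acrylate are taken as catalogue chemicals.

Step 1
Reactants: 1 prop-2-yn-1-ol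
Product: 2 (Z)-3-iodo-2-methylprop-2-en-1-ol
Conditions: MeMgBr, CuI (cat.), THF, −10 °C to rt; then I2, −78 to 0 °C
Reagents that add atoms: methylmagnesium bromide C[Mg]Br; iodine II
Why: Alkoxide-directed anti-carbomagnesiation gives a chelated (Z)-alkenylmagnesium that is iodinated with retention, which fixes the Z geometry of the later C4=C5 bond.

Step 2
Reactants: 2 (Z)-3-iodo-2-methylprop-2-en-1-ol
Product: 3 (Z)-3-bromo-1-iodo-2-methylprop-1-ene
Conditions: CBr4, PPh3, CH2Cl2, 0 °C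
Reagents that add atoms: carbon tetrabromide BrC(Br)(Br)Br
Why: Appel bromination of a primary allylic alcohol under neutral conditions leaves the iodoalkene geometry untouched.

Step 3
Reactants: 3 (Z)-3-bromo-1-iodo-2-methylprop-1-ene; 4 acetaldehyde N,N-dimethylhydrazone
Product: 6 (Z)-5-iodo-4-methylpent-4-enal, via hydrazone 5 (not isolated)
Conditions: LDA, THF, −78 to 0 °C; then 3, −78 °C to rt; then aq. oxalic acid, Et2O, rt
Reagents that add atoms: water O
Why: Alkylation of the lithiated aldehyde hydrazone (aza-enolate alkylation) by the allylic bromide in SN2 fashion and mild hydrolysis give the two-carbon-homologated aldehyde without self-aldol reaction.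

Step 4
Reactants: 6 (Z)-5-iodo-4-methylpent-4-enal; 7 trans-but-2-ene
Product: 9 (3R,4S,7Z)-8-iodo-3,7-dimethylocta-1,7-dien-4-ol, via crotylborane 8 (not isolated)
Conditions: 7, KOt-Bu, n-BuLi, THF, −78 to −45 °C; (+)-B-methoxydiisopinocampheylborane, −78 °C; BF3·OEt2; then 6, −78 °C; NaOH, H2O2, 0 °C to rt
Reagents that add atoms: none
Why: Brown crotylboration through a closed chair transition state should give the anti C1-OH/C10-CH3 pair from the (E)-crotyl unit, while the isopinocampheyl ligands derived from (−)-α-pinene direct attack to the Re face of the aldehyde, setting C1 (S) and C10 (R).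

Step 5
Reactants: 9 (3R,4S,7Z)-8-iodo-3,7-dimethylocta-1,7-dien-4-ol
Product: 10 (3R,4S,7Z)-8-iodo-3,7-dimethylocta-1,7-dien-4-yl acetate
Conditions: Ac2O, pyridine, DMAP (cat.), CH2Cl2, rt
Reagents that add atoms: acetic anhydride CC(=O)OC(C)=O
Why: DMAP-catalysed acetylation installs the final C1 acetate early, since no later step uses a hydride or strong nucleophile.

Step 6
Reactants: 10 (3R,4S,7Z)-8-iodo-3,7-dimethylocta-1,7-dien-4-yl acetate
Product: 11 (3R,4S,7Z)-1-hydroxy-8-iodo-3,7-dimethyloct-7-en-4-yl acetate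
Conditions: 9-BBN, THF, 0 °C to rt; then 30% H2O2, aq. NaOAc, 0 °C
Reagents that add atoms: hydrogen peroxide OO
Why: Anti-Markovnikov hydroboration with the bulky 9-BBN is selective for the monosubstituted alkene over the trisubstituted iodoalkene and the acetate, and the buffered oxidation spares the ester.

Step 7
Reactants: 11 (3R,4S,7Z)-1-hydroxy-8-iodo-3,7-dimethyloct-7-en-4-yl acetate
Product: 12 (3R,4S,7Z)-8-iodo-3,7-dimethyl-1-oxooct-7-en-4-yl acetate
Conditions: Dess–Martin periodinane, NaHCO3, CH2Cl2, 0 °C to rt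
Reagents that add atoms: none
Why: Dess–Martin oxidation of the primary alcohol gives the C8 aldehyde under neutral conditions.

Step 8
Reactants: 12 (3R,4S,7Z)-8-iodo-3,7-dimethyl-1-oxooct-7-en-4-yl acetate; 13 allyl 4-methoxyphenyl ether
Product: 15 (3S,4S,6R,7S,10Z)-4-hydroxy-11-iodo-3-(4-methoxyphenoxy)-6,10-dimethylundeca-1,10-dien-7-yl acetate, via allylborane 14 (not isolated)
Conditions: 13, s-BuLi, THF, −78 °C; (+)-B-methoxydiisopinocampheylborane; BF3·OEt2; then 12, −78 °C; 30% H2O2, aq. NaOAc, 0 °C to rt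
Reagents that add atoms: none
Why: Brown alkoxyallylboration: the chelated (Z)-γ-aryloxyallyl anion is transferred to boron and adds through a chair transition state to give the syn C7-OAr/C8-OH pair, the same pinene antipode again selecting the Re face so that C8 is (S) and the temporary C7 centre is β.

Step 9
Reactants: 15 (3S,4S,6R,7S,10Z)-4-hydroxy-11-iodo-3-(4-methoxyphenoxy)-6,10-dimethylundeca-1,10-dien-7-yl acetate
Product: 16 (3S,4S,6R,7S,10Z)-7-acetoxy-11-iodo-3-(4-methoxyphenoxy)-6,10-dimethylundeca-1,10-dien-4-yl (E)-2-methylbut-2-enoate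
Conditions: (E)-2-methylbut-2-enoyl chloride, pyridine, DMAP (cat.), CH2Cl2, 0 °C to rt
Reagents that add atoms: tigloyl chloride C/C=C(\C)C(Cl)=O
Why: DMAP-catalysed acylation of the only free hydroxyl places the tiglate on C8 with its E geometry unchanged.

Step 10
Reactants: 16 (3S,4S,6R,7S,10Z)-7-acetoxy-11-iodo-3-(4-methoxyphenoxy)-6,10-dimethylundeca-1,10-dien-4-yl (E)-2-methylbut-2-enoate
Product: 17 (2R,3S,5R,6S,9Z)-6-acetoxy-10-iodo-2-(4-methoxyphenoxy)-5,9-dimethyl-1-oxodec-9-en-3-yl (E)-2-methylbut-2-enoate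
Conditions: OsO4 (cat.), NaIO4, 2,6-lutidine, dioxane/H2O, rt
Reagents that add atoms: sodium periodate [Na+].[O-]I(=O)(=O)=O; osmium tetroxide O=[Os](=O)(=O)=O (catalytic oxygen carrier)
Why: Johnson–Lemieux cleavage: OsO4 should dihydroxylate the unhindered monosubstituted alkene in preference to the electron-poor iodoalkene and tiglate, and periodate cleaves the diol to the C6 aldehyde.

Step 11
Reactants: 17 (2R,3S,5R,6S,9Z)-6-acetoxy-10-iodo-2-(4-methoxyphenoxy)-5,9-dimethyl-1-oxodec-9-en-3-yl (E)-2-methylbut-2-enoate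
Product: 18 (1S,6S,7S,8S,10R,4Z)-1-acetoxy-6-hydroxy-7-(4-methoxyphenoxy)-4,10-dimethylcyclodec-4-en-8-yl (E)-2-methylbut-2-enoate
Conditions: CrCl2, NiCl2 (cat.), DMSO, rt, high dilution
Reagents that add atoms: none
Why: Intramolecular Nozaki–Hiyama–Kishi reaction: the alkenylchromium species adds only to the aldehyde with retention of the Z geometry, closing the C5–C6 bond of the ten-membered ring, and Felkin–Anh attack anti to the poorly chelating C7 aryloxy group is expected to give the 6,7-anti (6β) alcohol.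

Step 12
Reactants: 18 (1S,6S,7S,8S,10R,4Z)-1-acetoxy-6-hydroxy-7-(4-methoxyphenoxy)-4,10-dimethylcyclodec-4-en-8-yl (E)-2-methylbut-2-enoate
Product: 19 (1S,4R,5S,6R,7S,8S,10R)-1-acetoxy-4,5-epoxy-6-hydroxy-7-(4-methoxyphenoxy)-4,10-dimethylcyclodecan-8-yl (E)-2-methylbut-2-enoate
Conditions: mCPBA, NaHCO3, CH2Cl2, 0 °C
Reagents that add atoms: 3-chloroperoxybenzoic acid OOC(=O)c1cccc(Cl)c1
Why: Henbest hydroxyl-directed epoxidation of the only electron-rich alkene: with H-6 held in the alkene plane by A(1,3) strain, delivery next to the hydroxyl should give the threo isomer (epoxide trans to 6-OH across the ring), as with acyclic (Z)-allylic alcohols and medium-ring (Z)-cycloalkenols, setting C4 (R) and C5 (S).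

Step 13
Reactants: 19 (1S,4R,5S,6R,7S,8S,10R)-1-acetoxy-4,5-epoxy-6-hydroxy-7-(4-methoxyphenoxy)-4,10-dimethylcyclodecan-8-yl (E)-2-methylbut-2-enoate
Product: 20 (1S,4R,5S,6R,7R,8S,10R)-1-acetoxy-4,5-epoxy-7-(4-methoxyphenoxy)-4,10-dimethyl-6-(methylsulfonyloxy)cyclodecan-8-yl (E)-2-methylbut-2-enoate
Conditions: MsCl, Et3N, CH2Cl2, −20 to 0 °C
Reagents that add atoms: methanesulfonyl chloride CS(Cl)(=O)=O
Why: Sulfonylation at oxygen proceeds with retention, so the 6β-hydroxyl becomes a 6β leaving group that also protects C6 during the next two steps.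

Step 14
Reactants: 20 (1S,4R,5S,6R,7R,8S,10R)-1-acetoxy-4,5-epoxy-7-(4-methoxyphenoxy)-4,10-dimethyl-6-(methylsulfonyloxy)cyclodecan-8-yl (E)-2-methylbut-2-enoate
Product: 21 (1S,4R,5S,6R,7R,8S,10R)-1-acetoxy-4,5-epoxy-7-hydroxy-4,10-dimethyl-6-(methylsulfonyloxy)cyclodecan-8-yl (E)-2-methylbut-2-enoate
Conditions: (NH4)2Ce(NO3)6, pyridine, MeCN/H2O (4:1), 0 °C
Reagents that add atoms: none
Why: Oxidative dearylation of the 4-methoxyphenyl ether by tetravalent cerium (single-electron oxidation, ipso attack of water) frees the C7 hydroxyl, and pyridine buffering should protect the epoxide.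

Step 15
Reactants: 21 (1S,4R,5S,6R,7R,8S,10R)-1-acetoxy-4,5-epoxy-7-hydroxy-4,10-dimethyl-6-(methylsulfonyloxy)cyclodecan-8-yl (E)-2-methylbut-2-enoate
Product: 22 (1S,4R,5S,6S,8S,10R)-1-acetoxy-4,5-epoxy-4,10-dimethyl-6-(methylsulfonyloxy)-7-oxocyclodecan-8-yl (E)-2-methylbut-2-enoate
Conditions: Dess–Martin periodinane, NaHCO3, CH2Cl2, 0 °C to rt
Reagents that add atoms: none
Why: Neutral Dess–Martin oxidation removes the temporary C7 stereocenter and gives the α-mesyloxy ketone without enolisation.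

Step 16
Reactants: 23 ethyl 2-(diethoxyphosphoryl)acrylate; 24 4-methoxybenzyl alcohol
Product: 25 ethyl 2-(diethoxyphosphoryl)-3-[(4-methoxybenzyl)oxy]propanoate (racemic)
Conditions: Cs2CO3 (cat.), MeCN, rt
Reagents that add atoms: none
Why: Base-catalysed oxa-Michael addition of the alcohol to the doubly activated vinylphosphonate installs the protected C13 oxygen.

Step 17
Reactants: 25 ethyl 2-(diethoxyphosphoryl)-3-[(4-methoxybenzyl)oxy]propanoate
Product: 26 2-(diethoxyphosphoryl)-3-[(4-methoxybenzyl)oxy]propanoic acid (racemic)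
Conditions: LiOH·H2O, THF/H2O, 0 °C to rt; then aq. HCl to pH 2
Reagents that add atoms: lithium hydroxide [Li+].[OH-]
Why: Saponification of the carboxylic ester is much faster than that of the phosphonate esters, and the labile C2 centre is irrelevant because it becomes sp2.

Step 18
Reactants: 22 (1S,4R,5S,6S,8S,10R)-1-acetoxy-4,5-epoxy-4,10-dimethyl-6-(methylsulfonyloxy)-7-oxocyclodecan-8-yl (E)-2-methylbut-2-enoate; 26 2-(diethoxyphosphoryl)-3-[(4-methoxybenzyl)oxy]propanoic acid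
Product: 28 (1S,4R,5S,6S,8S,10R)-1-acetoxy-4,5-epoxy-13-[(4-methoxybenzyl)oxy]-8-tigloyloxygermacr-7(11)-en-12,6-olide, via phosphonate ester 27 (not isolated)
Conditions: 26, Cs2CO3, DMF, 0 °C to rt; then LiCl, i-Pr2NEt, MeCN, rt
Reagents that add atoms: none
Why: The cesium carboxylate of 26 displaces the C6 mesylate of 22 by SN2 (the known alkylation of carboxylates by α-sulfonyloxy or α-halo ketones), forming O–C6 with inversion so that the 6β-mesylate gives the 6α-acyloxy ketone 27. LiCl and i-Pr2NEt (Masamune–Roush conditions) then form the lithium-chelated phosphonate carbanion, which adds to the C7 ketone and collapses through the oxaphosphetane to the C7=C11 bond, the standard intramolecular Horner–Wadsworth–Emmons route from α-acyloxy ketones to butenolides. The five-membered lactone closes by 5-exo-trig attack of C11 on the C7 carbonyl, and the new alkene is endocyclic and tetrasubstituted, so no E/Z question arises. The only new stereocenter, C6, is fixed by the stereospecific inversion, while C1, C4, C5, C8 and C10 are untouched. The step needs substitution at C6 instead of at the epoxide carbons (secured by the adjacent carbonyl and the weakly basic carboxylate) and deprotonation of the phosphonate instead of H-6 or H-8 (secured by lithium chelation and the weak amine base, which should also spare the β,γ-epoxy ketone from E1cB opening). C13 is carried as a 4-methoxybenzyl ether, not as the acetate, because an alkoxide is too poor a leaving group to be expelled from the phosphonate anion.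

Step 19
Reactants: 28 (1S,4R,5S,6S,8S,10R)-1-acetoxy-4,5-epoxy-13-[(4-methoxybenzyl)oxy]-8-tigloyloxygermacr-7(11)-en-12,6-olide
Product: 29 (1S,4R,5S,6S,8S,10R)-1-acetoxy-4,5-epoxy-13-hydroxy-8-tigloyloxygermacr-7(11)-en-12,6-olide
Conditions: DDQ, CH2Cl2/pH 7 buffer, 0 °C to rt
Reagents that add atoms: none
Why: DDQ cleaves the electron-rich benzylic ether by hydride abstraction and hydrolysis under neutral conditions that the epoxide, esters and butenolide tolerate.

Step 20
Reactants: 29 (1S,4R,5S,6S,8S,10R)-1-acetoxy-4,5-epoxy-13-hydroxy-8-tigloyloxygermacr-7(11)-en-12,6-olide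
Product: 30 (1S,4R,5S,6S,8S,10R)-1,13-diacetoxy-4,5-epoxy-8-tigloyloxygermacr-7(11)-en-12,6-olide (CNP0287840.1)
Conditions: Ac2O, pyridine, DMAP (cat.), CH2Cl2, 0 °C
Reagents that add atoms: acetic anhydride CC(=O)OC(C)=O
Why: Acetylation of the primary allylic alcohol under mild base completes the target without disturbing the butenolide γ-position.

Compound list
1 | prop-2-yn-1-ol | C#CCO | starting material
2 | (Z)-3-iodo-2-methylprop-2-en-1-ol | OC/C(C)=C\I | intermediate
3 | (Z)-3-bromo-1-iodo-2-methylprop-1-ene | BrC/C(C)=C\I | intermediate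
4 | acetaldehyde N,N-dimethylhydrazone | C/C=N/N(C)C | starting material
5 | N,N-dimethylhydrazone of (Z)-5-iodo-4-methylpent-4-enal | CN(C)/N=C/CC/C(C)=C\I | intermediate (not isolated)
6 | (Z)-5-iodo-4-methylpent-4-enal | O=CCC/C(C)=C\I | intermediate
7 | trans-but-2-ene | C/C=C/C | starting material
8 | B-[(E)-but-2-enyl]diisopinocampheylborane (isopinocampheyl groups from (−)-α-pinene) | C/C=C/CB([C@H]1C[C@H]2C[C@@H]([C@@H]1C)C2(C)C)[C@H]1C[C@H]2C[C@@H]([C@@H]1C)C2(C)C | intermediate (not isolated)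
9 | (3R,4S,7Z)-8-iodo-3,7-dimethylocta-1,7-dien-4-ol | C=C[C@@H](C)[C@@H](O)CC/C(C)=C\I | intermediate
10 | (3R,4S,7Z)-8-iodo-3,7-dimethylocta-1,7-dien-4-yl acetate | C=C[C@@H](C)[C@@H](OC(C)=O)CC/C(C)=C\I | intermediate
11 | (3R,4S,7Z)-1-hydroxy-8-iodo-3,7-dimethyloct-7-en-4-yl acetate | OCC[C@@H](C)[C@@H](OC(C)=O)CC/C(C)=C\I | intermediate
12 | (3R,4S,7Z)-8-iodo-3,7-dimethyl-1-oxooct-7-en-4-yl acetate | O=CC[C@@H](C)[C@@H](OC(C)=O)CC/C(C)=C\I | intermediate
13 | allyl 4-methoxyphenyl ether | C=CCOc1ccc(OC)cc1 | starting material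
14 | B-[(Z)-3-(4-methoxyphenoxy)prop-2-enyl]diisopinocampheylborane | COc1ccc(O/C=C\CB([C@H]2C[C@H]3C[C@@H]([C@@H]2C)C3(C)C)[C@H]2C[C@H]3C[C@@H]([C@@H]2C)C3(C)C)cc1 | intermediate (not isolated)
15 | (3S,4S,6R,7S,10Z)-4-hydroxy-11-iodo-3-(4-methoxyphenoxy)-6,10-dimethylundeca-1,10-dien-7-yl acetate | C=C[C@H](Oc1ccc(OC)cc1)[C@@H](O)C[C@@H](C)[C@@H](OC(C)=O)CC/C(C)=C\I | intermediate
16 | (3S,4S,6R,7S,10Z)-7-acetoxy-11-iodo-3-(4-methoxyphenoxy)-6,10-dimethylundeca-1,10-dien-4-yl (E)-2-methylbut-2-enoate | C=C[C@H](Oc1ccc(OC)cc1)[C@@H](OC(=O)/C(C)=C/C)C[C@@H](C)[C@@H](OC(C)=O)CC/C(C)=C\I | intermediate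
17 | (2R,3S,5R,6S,9Z)-6-acetoxy-10-iodo-2-(4-methoxyphenoxy)-5,9-dimethyl-1-oxodec-9-en-3-yl (E)-2-methylbut-2-enoate | O=C[C@H](Oc1ccc(OC)cc1)[C@@H](OC(=O)/C(C)=C/C)C[C@@H](C)[C@@H](OC(C)=O)CC/C(C)=C\I | intermediate
18 | (1S,6S,7S,8S,10R,4Z)-1-acetoxy-6-hydroxy-7-(4-methoxyphenoxy)-4,10-dimethylcyclodec-4-en-8-yl tiglate (1α-OAc, 6β-OH, 7β-OAr, 8α-OTig, 10α-CH3) | C/C=C(\C)C(=O)O[C@H]1C[C@@H](C)[C@@H](OC(C)=O)CC/C(C)=C\[C@H](O)[C@@H]1Oc2ccc(OC)cc2 | intermediate
19 | (1S,4R,5S,6R,7S,8S,10R)-4α,5α-epoxide of 18 (6β-OH) | C/C=C(\C)C(=O)O[C@H]1C[C@@H](C)[C@@H](OC(C)=O)CC[C@@]2(C)O[C@H]2[C@H](O)[C@@H]1Oc3ccc(OC)cc3 | intermediate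
20 | (1S,4R,5S,6R,7R,8S,10R)-6β-mesylate of 19 | C/C=C(\C)C(=O)O[C@H]1C[C@@H](C)[C@@H](OC(C)=O)CC[C@@]2(C)O[C@H]2[C@H](OS(C)(=O)=O)[C@@H]1Oc3ccc(OC)cc3 | intermediate
21 | (1S,4R,5S,6R,7R,8S,10R)-7β-alcohol (6β-OMs, 4α,5α-epoxide) | C/C=C(\C)C(=O)O[C@H]1C[C@@H](C)[C@@H](OC(C)=O)CC[C@@]2(C)O[C@H]2[C@H](OS(C)(=O)=O)[C@@H]1O | intermediate
22 | (1S,4R,5S,6S,8S,10R)-1-acetoxy-4,5-epoxy-4,10-dimethyl-6-(methylsulfonyloxy)-7-oxocyclodecan-8-yl tiglate (6β-OMs) | C/C=C(\C)C(=O)O[C@H]1C[C@@H](C)[C@@H](OC(C)=O)CC[C@@]2(C)O[C@H]2[C@H](OS(C)(=O)=O)C1=O | intermediate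
23 | ethyl 2-(diethoxyphosphoryl)acrylate | CCOC(=O)C(=C)P(=O)(OCC)OCC | starting material
24 | 4-methoxybenzyl alcohol | COc1ccc(CO)cc1 | starting material
25 | ethyl 2-(diethoxyphosphoryl)-3-[(4-methoxybenzyl)oxy]propanoate (racemic) | CCOC(=O)C(COCc1ccc(OC)cc1)P(=O)(OCC)OCC | intermediate
26 | 2-(diethoxyphosphoryl)-3-[(4-methoxybenzyl)oxy]propanoic acid (racemic) | OC(=O)C(COCc1ccc(OC)cc1)P(=O)(OCC)OCC | intermediate
27 | 6α-[2-(diethoxyphosphoryl)-3-(4-methoxybenzyloxy)propanoyloxy] ketone (6R; epimers at the phosphonate carbon) | C/C=C(\C)C(=O)O[C@H]1C[C@@H](C)[C@@H](OC(C)=O)CC[C@@]2(C)O[C@H]2[C@@H](OC(=O)C(COCc3ccc(OC)cc3)P(=O)(OCC)OCC)C1=O | intermediate (not isolated)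
28 | (1S,4R,5S,6S,8S,10R)-1-acetoxy-4,5-epoxy-13-[(4-methoxybenzyl)oxy]-8-tigloyloxygermacr-7(11)-en-12,6-olide | C/C=C(\C)C(=O)O[C@H]1C[C@@H](C)[C@@H](OC(C)=O)CC[C@@]2(C)O[C@H]2[C@H]2OC(=O)C(COCc3ccc(OC)cc3)=C12 | intermediate
29 | (1S,4R,5S,6S,8S,10R)-1-acetoxy-4,5-epoxy-13-hydroxy-8-tigloyloxygermacr-7(11)-en-12,6-olide | C/C=C(\C)C(=O)O[C@H]1C[C@@H](C)[C@@H](OC(C)=O)CC[C@@]2(C)O[C@H]2[C@H]2OC(=O)C(CO)=C12 | intermediate
30 | (1S,4R,5S,6S,8S,10R)-1,13-diacetoxy-4,5-epoxy-8-tigloyloxygermacr-7(11)-en-12,6-olide | C/C=C(\C)C(=O)O[C@H]1C[C@@H](C)[C@@H](OC(C)=O)CC[C@@]2(C)O[C@H]2[C@H]2OC(=O)C(COC(C)=O)=C12 | target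

Total step count: 20. Longest linear sequence: 18 (steps 1–15 and 18–20; steps 16–17 make the side fragment).

Steps most likely to fail

Step 18. The risk is slow substitution at the hindered C6 carbon, or enolisation of the β,γ-epoxy ketone under base, with loss of the C6 configuration or opening of the epoxide. The fallback sets out from 19 and inverts C6 at the alcohol stage, where no enolisable ketone is present. Mitsunobu reaction with chloroacetic acid (PPh3, DIAD, toluene, 0 °C) gives the 6α-chloroacetate F1. (NH4)2Ce(NO3)6 with pyridine frees the C7 hydroxyl to give F2, and Dess–Martin periodinane gives ketone F3. Thiourea and NaHCO3 in EtOH remove the chloroacetate to give the 6α-hydroxy ketone F4. Acylation of F4 with 26 (DCC, DMAP cat., CH2Cl2, 0 °C) makes the lactone C–O bond with retention and gives 27, now isolated, which LiCl and i-Pr2NEt close to 28, where the route is rejoined.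

Step 11. The risk is poor facial selectivity at C6 in the ring-closing addition. The fallback sets out from 17: the cyclisation is run as in step 11, and the mixture of 18 and its C6 epimer F5 is oxidised with Dess–Martin periodinane to the single enone F6. Reagent-controlled reduction with (S)-Me-CBS oxazaborolidine and BH3·SMe2 (alkenyl arm as the large group) returns 18.

Step 12. The risk is epoxidation on the wrong face through hydrogen-bonded delivery from an unexpected ring conformer. The fallback sets out from 18: the hydroxyl is masked as the triethylsilyl ether F7 (TESOTf, 2,6-lutidine, CH2Cl2, −78 °C). Dimethyldioxirane in acetone at 0 °C epoxidises F7 under purely steric, peripheral approach control to give F8. HF·pyridine in THF/pyridine then returns 19.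

Further compounds
F1 | step 18 | 6α-chloroacetate of the 4α,5α-epoxy-7β-(4-methoxyphenoxy) ring compound (C6 inverted relative to 19) | C/C=C(\C)C(=O)O[C@H]1C[C@@H](C)[C@@H](OC(C)=O)CC[C@@]2(C)O[C@H]2[C@@H](OC(=O)CCl)[C@@H]1Oc3ccc(OC)cc3
F2 | step 18 | 6α-chloroacetoxy-7β-alcohol | C/C=C(\C)C(=O)O[C@H]1C[C@@H](C)[C@@H](OC(C)=O)CC[C@@]2(C)O[C@H]2[C@@H](OC(=O)CCl)[C@@H]1O
F3 | step 18 | 6α-chloroacetoxy-7-ketone | C/C=C(\C)C(=O)O[C@H]1C[C@@H](C)[C@@H](OC(C)=O)CC[C@@]2(C)O[C@H]2[C@@H](OC(=O)CCl)C1=O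
F4 | step 18 | 6α-hydroxy-7-ketone | C/C=C(\C)C(=O)O[C@H]1C[C@@H](C)[C@@H](OC(C)=O)CC[C@@]2(C)O[C@H]2[C@@H](O)C1=O
F5 | step 11 | C6 epimer of 18 (6α-OH) | C/C=C(\C)C(=O)O[C@H]1C[C@@H](C)[C@@H](OC(C)=O)CC/C(C)=C\[C@@H](O)[C@@H]1Oc2ccc(OC)cc2
F6 | step 11 | (4Z)-cyclodec-4-en-6-one (enone from 18 and F5) | C/C=C(\C)C(=O)O[C@H]1C[C@@H](C)[C@@H](OC(C)=O)CC/C(C)=C\C(=O)[C@@H]1Oc2ccc(OC)cc2
F7 | step 12 | 6β-triethylsilyl ether of 18 | C/C=C(\C)C(=O)O[C@H]1C[C@@H](C)[C@@H](OC(C)=O)CC/C(C)=C\[C@H](O[Si](CC)(CC)CC)[C@@H]1Oc2ccc(OC)cc2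
F8 | step 12 | 6β-triethylsilyl ether of 19 | C/C=C(\C)C(=O)O[C@H]1C[C@@H](C)[C@@H](OC(C)=O)CC[C@@]2(C)O[C@H]2[C@H](O[Si](CC)(CC)CC)[C@@H]1Oc3ccc(OC)cc3
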